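(Its constants are assumed; the rest is arithmetic.)

Target sits at the end of a four-step chain, and the substrate that feeds that chain also condenses with itself, so each portion of substrate has two fates. You want the amount of target after 2.0 min across a row of rising charges.

| setting | theta | eta | epsilon | gamma | beta |
|---|---|---|---|---|---|
| substrate | 0.060 M | 0.12 M | 0.25 M | 0.50 M | 1.0 M |
| time | 2.0 min | 2.0 min | 2.0 min | 2.0 min | 2.0 min |

    substrate → intermediate A (k1 = 0.015 /s)
    intermediate A → intermediate B (k2 = 0.027 /s)
    intermediate B → intermediate C (k3 = 0.099 /s)
    intermediate C → target (k4 = 0.032 /s)
    2 substrate → self-condensation product (k5 = 0.51 /M/s)

- percent here means substrate units held: one self-condensation product counts as two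
- for a step with 2 of a species take k times the square, and two of it per event
- "hardly changes" means that all values lie within two and a half points (for a concentration: within two and a half percent of the largest)
- run time (theta): 2.0 min

1. amount of target at the end, in percent of the substrate charged for theta, eta, epsilon, gamma, beta, in this order
2. the shape of the row from first to last (hardly changes / falls all the way / rises all the way / rises, then falls / falls, then rises)

Start with one number. Call D the rate at which self-condensation uses substrate over the rate at which the first step uses it, taken at the charge: 2 times 0.51 /M/s times the charge, divided by 0.015 /s. For theta, D is 4.08.

The first way to the target's share freezes the flask at its start. The share entering the chain is then one over one plus D, or 19.7 % of the charge in theta.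

The second way lets the substrate fall. With a fraction s of the charge left, the share is one over one plus Ds. Averaged over s from one down to zero, that gives the natural logarithm of one plus D, divided by D. For theta this is 39.8 %. Call it the ceiling: the overall selectivity, the part of the charge that has passed the first step once the substrate is gone. Time does not appear in it, and the later steps have no side exit.

In theta the second way gives twice what the first gives, and the first one cheats. It holds the starting ratio for the whole run, yet self-condensation goes with the square of the substrate and fades as s falls, so the ceiling stands higher.

From theta to beta, D grows by 1.22 powers of ten, and the average falls as D grows, so I commit to a falling row. Target after 2.0 min must also lie under the ceiling: the ceiling counts what has passed the first step, and target has passed the steps after it as well. Those steps have half-lives of 0.428 min, 0.117 min and 0.361 min, which sum to 0.906 min against a run of 2.0 min. My reckoning stops at that bound and gives no row of its own.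

The forecast gives 23.3 %, 16.9 %, 11.2 %, 7.2 % and 4.4 %, a row that falls all the way, on the grounds that “each increase in charge diverts more substrate”. Its theta value lies under my ceiling.

The flask gives 23.0 %, 16.6 %, 10.9 %, 7.00 % and 4.30 %: the row falls all the way, as the forecast said. In theta at 2.00 min, the 23.0 % of target stands beside 17.1 % still held as substrate and the three intermediates. The slowest mode of theta at that time has a half-life of 0.590 min, shorter than the run, and at 20.0 min target in theta reads 39.8 % against the ceiling of 39.8 %. In beta, D is 68.0 and the ceiling 6.23 %, and target at 20.0 min reads 6.23 %.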